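The route rests on disconnecting the 1,2-dioxane (O1–O2–C3–C4–C5–C6) at O2–C3 and C5–C6 into a peroxycarbenium ion (C6–O1–O2) and a 1,3-dioxygenated three-carbon unit (C3–C5). In one flask a chiral 1,3-bis(silyloxy)allylstannane adds through its oxygen-bearing γ-carbon to the ketone-derived peroxycarbenium ion, and the enol silane thus released is captured by the peroxide as a cyclic peroxyacetal. The step exploits the 1,3-relationship of the oxygenated ring carbons C3 and C5 and the peroxyketal oxidation level of quaternary C6. The acetal carbon C3 later accepts the terpenoid as an alkenyltrifluoroborate by axial attack on the lactone-locked peroxycarbenium ion; the decalin comes from larixol.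

Key step: step 14

Remark: the target as drawn has a trans-fused lactone/dioxane with the C3 side chain axial, so the route uses stereospecific or stereoelectronically controlled bond formations rather than equilibration.
Remark: the mixed-ketal carbon C13 in 4–8 and the peroxyacetal carbon C3 in 24–28 are anomeric mixtures and carry no descriptor; both centres are erased later (steps 7 and 17).
Remark: labdane locants are used for the decalin; larixol (1), 1,1,3,3-tetramethoxypropane (14) and the silyl enyne 21 are taken as purchasable.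

Step 1
Reactants: 1 (+)-larixol
Product: 2 6α-hydroxy-14,15-dinorlabd-8(17)-en-13-one
Conditions: KMnO4, MgSO4, acetone–H2O, 0 °C
Reagents that add atoms: none
Why: Permanganate oxidative cleavage of the tertiary vinyl carbinol (dihydroxylation, then glycol fission) removes C14 and C15 and leaves the methyl ketone, as known for manool-type side chains, while the hindered exocyclic alkene should survive at 0 °C.

Step 2
Reactants: 2 6α-hydroxy-14,15-dinorlabd-8(17)-en-13-one
Product: 4 13-methoxy-8α,13-epoxy-14,15-dinorlabdan-6α-ol (cyclic methyl ketal), via hydroxy ketone 3 (not isolated)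
Conditions: Mn(dpm)3 (10 mol%), PhSiH3, O2 (1 atm), iPrOH–CH2Cl2, 0 °C to rt; then MeOH, camphorsulfonic acid (cat.), rt
Reagents that add atoms: dioxygen O=O; methanol CO
Why: Mukaiyama hydration places the tertiary hydroxyl at C8 from the α-face, away from the axial C10 methyl, and acid-catalysed ketalisation then ties the 8α-hydroxyl and the ketone into one mixed cyclic ketal that protects both.

Step 3
Reactants: 4 cyclic methyl ketal
Product: 5 6α,18-epoxy-13-methoxy-8α,13-epoxy-14,15-dinorlabdane (tetrahydrofuran ether)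
Conditions: PhI(OAc)2, I2, cyclohexane, tungsten lamp, 40 °C
Reagents that add atoms: none
Why: Suárez hypoiodite reaction: the 6α-alkoxy radical abstracts hydrogen by 1,5-transfer from the peri-positioned equatorial 4α-methyl (C18), and iodination followed by ring closure gives the ether, fixing C4 with the oxidised carbon α.

Step 4
Reactants: 5 tetrahydrofuran ether
Product: 6 13-methoxy-8α,13-epoxy-14,15-dinorlabdan-18,6α-olide
Conditions: RuCl3·xH2O (5 mol%), NaIO4, CCl4–MeCN–H2O, rt
Reagents that add atoms: sodium periodate [Na+].[O-]I(=O)(=O)=O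
Why: RuO4 oxidation of a cyclic ether at its methylene carbon gives the γ-lactone; the ketal and the quaternary centres carry no oxidisable C–H next to oxygen except the slower tertiary C6–H.

Step 5
Reactants: 6 18,6α-olide
Product: 7 methyl 6α-hydroxy-13-methoxy-8α,13-epoxy-14,15-dinorlabdan-18-oate
Conditions: NaOMe (0.2 equiv), MeOH, rt
Reagents that add atoms: methanol CO
Why: Base-catalysed methanolysis (transesterification) of the strained peri-bridged lactone should give the hydroxy ester, the form in which this substitution pattern occurs in the target.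

Step 6
Reactants: 7 hydroxy ester
Product: 8 methyl 6α-(tert-butyldimethylsilyloxy)-13-methoxy-8α,13-epoxy-14,15-dinorlabdan-18-oate
Conditions: TBSCl, imidazole, DMAP (cat.), DMF, 50 °C
Reagents that add atoms: tert-butyldimethylsilyl chloride CC(C)(C)[Si](C)(C)Cl
Why: Standard silylation of the only free hydroxyl under non-acidic conditions that leave the mixed ketal intact.

Step 7
Reactants: 8 silyl ether ketal
Product: 9 methyl 6α-(tert-butyldimethylsilyloxy)-8α-hydroxy-13-oxo-14,15-dinorlabdan-18-oate
Conditions: pyridinium p-toluenesulfonate, acetone–H2O (10:1), 45 °C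
Reagents that add atoms: water O
Why: Mild acid hydrolysis of the mixed ketal releases the methyl ketone and the tertiary alcohol without touching the secondary silyl ether.

Step 8
Reactants: 9 hydroxy ketone
Product: 11 methyl 6α-(tert-butyldimethylsilyloxy)-8α-(triethylsilyloxy)-13-(trifluoromethylsulfonyloxy)-14,15-dinorlabd-13(16)-en-18-oate, via hydroxy enol triflate 10 (not isolated)
Conditions: KN(SiMe3)2 (2.2 equiv), THF, −78 °C; N-(5-chloro-2-pyridyl)triflimide; then Et3SiCl, −78 to 0 °C
Reagents that add atoms: N-(5-chloro-2-pyridyl)triflimide FC(F)(F)S(=O)(=O)N(c1ccc(Cl)cn1)S(=O)(=O)C(F)(F)F; triethylsilyl chloride CC[Si](Cl)(CC)CC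
Why: Kinetic deprotonation at the methyl group and O-triflation (Comins reagent) give the 1,1-disubstituted enol triflate, and the tertiary alkoxide is silylated in the same flask so that it cannot cyclise onto the alkene later.

Step 9
Reactants: 11 enol triflate
Product: 13 potassium alkenyltrifluoroborate (BF3K at C13, C13=C16 methylene), via pinacol boronate 12 (not isolated)
Conditions: B2pin2, PdCl2(PPh3)2 (3 mol%), PPh3, KOPh, toluene, 50 °C; then KHF2, MeOH–H2O, 0 °C
Reagents that add atoms: bis(pinacolato)diboron CC1(C)OB(OC1(C)C)B1OC(C)(C)C(C)(C)O1; potassium hydrogen difluoride [K+].F.[F-]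
Why: Miyaura borylation of the alkenyl triflate followed by fluoride exchange gives the bench-stable trifluoroborate needed for step 17.

Step 10
Reactants: 14 1,1,3,3-tetramethoxypropane
Product: 16 (E)-3-(tert-butyldimethylsilyloxy)acrolein, via sodium malonaldehyde enolate 15 (not isolated)
Conditions: 1 M HCl, 50 °C; NaOH to pH 10, evaporate; then TBSCl, THF, 0 °C
Reagents that add atoms: water O; tert-butyldimethylsilyl chloride CC(C)(C)[Si](C)(C)Cl
Why: Acetal hydrolysis gives malonaldehyde as its sodium enolate, and O-silylation gives the E-configured vinylogous silyl formate.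

Step 11
Reactants: 16 (E)-3-(tert-butyldimethylsilyloxy)acrolein
Product: 18 (E)-3-(tert-butyldimethylsilyloxy)acryloyl tributylstannane, via lithium stannyl alkoxide 17 (not isolated)
Conditions: Bu3SnLi (from Bu3SnH and LiN(iPr)2), THF, −78 °C; then 1,1'-(azodicarbonyl)dipiperidine, −78 to 0 °C
Reagents that add atoms: tributylstannyllithium [Li][Sn](CCCC)(CCCC)CCCC
Why: 1,2-Addition of the stannyl anion to the enal and in situ hydride transfer from the alkoxide to the azodicarboxamide gives the acylstannane (Marshall protocol).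

Step 12
Reactants: 18 acylstannane
Product: 20 (S,E)-[1,3-bis(tert-butyldimethylsilyloxy)allyl]tributylstannane, via hydroxystannane 19 (not isolated)
Conditions: (R)-BINAL-H [LiAlH(OEt)((R)-1,1'-bi-2-naphtholate)], THF, −78 °C; then TBSOTf, 2,6-lutidine, CH2Cl2, −78 °C
Reagents that add atoms: tert-butyldimethylsilyl triflate CC(C)(C)[Si](C)(C)OS(=O)(=O)C(F)(F)F
Why: BINAL-H reduction of enoyl stannanes sets the stannyl carbinol centre by reagent control (the BINAL-H enantiomer is the one that gives the S carbinol), and immediate silylation stabilises it.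

Step 13
Reactants: 21 trimethyl(3-methylbut-3-en-1-yn-1-yl)silane
Product: 22 2-hydroperoxy-2-methoxy-4-(trimethylsilyl)but-3-yne (racemic hydroperoxy ketal)
Conditions: O3, CH2Cl2–MeOH (4:1), −78 °C; N2 purge
Reagents that add atoms: ozone [O-][O+]=O; methanol CO
Why: Criegee ozonolysis of the 1,1-disubstituted alkene gives the more substituted carbonyl oxide, which methanol traps as the hydroperoxy ketal; the silylalkyne reacts far more slowly with ozone.

Step 14
Reactants: 20 (S,E)-[1,3-bis(tert-butyldimethylsilyloxy)allyl]tributylstannane; 22 hydroperoxy ketal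
Product: 25 (5S,6R)-3-methoxy-6-methyl-5-(tert-butyldimethylsilyloxy)-6-[(trimethylsilyl)ethynyl]-1,2-dioxane, via silyl peroxide enol silane 23 (not isolated), via cyclic silyl peroxyacetal 24 (not isolated)
Conditions: TMSOTf (1.2 equiv), CH2Cl2, −78 °C; then MeOH, camphorsulfonic acid, −40 to 0 °C
Reagents that add atoms: methanol CO
Why: TMSOTf silylates and ionises 22 to a peroxycarbenium ion, which the oxygen-bearing γ-carbon of 20 attacks in an anti SE2′ reaction (C5–C6 bond) with loss of tin to give enol silane 23; the silyl peroxide then closes 6-exo-trig onto the oxocarbenium ion formed by protonation of the enol silane (O2–C3 bond), and methanol exchanges the anomeric silyl ether. The closest known reactions are the Lewis-acid allylation of peroxyketals by allylstannanes and allylsilanes, the syn-selective additions of γ-silyloxyallylstannanes, and peroxyacetal formation from hydroperoxides and enol ethers. C5 is set by chirality transfer from the stannyl carbinol carbon (electrophile anti to tin, silyloxy group inside). C6 is set by the open antiperiplanar transition state, in which the slim alkynyl group rather than methyl sits gauche to the silyloxy group; this gives the C5–O/C6–O anti isomer that a trans-fused lactone needs. C3 is only an acetal carbon here and is set in step 17. Both allyl termini carry the same silyloxy group, so α- versus γ-attack is degenerate, and the β-tin effect directs bond formation to the oxygen-bearing carbon rather than to the central carbon.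

Step 15
Reactants: 25 alkynyl dioxane
Product: 26 2-[(5S,6R)-3-methoxy-6-methyl-5-(tert-butyldimethylsilyloxy)-1,2-dioxan-6-yl]acetic acid
Conditions: Cy2BH, THF, 0 °C; then H2O2, NaHCO3 buffer (pH 8), 0 °C; acidify to pH 4
Reagents that add atoms: hydrogen peroxide OO; water O
Why: Zweifel hydroboration–oxidation of a 1-silylalkyne places boron on the silylated carbon, and oxidation converts the alkyne into the homologous acetic acid without changing C6.

Step 16
Reactants: 26 silyloxy acid
Product: 28 trans-fused peroxyacetal lactone (3-methoxy-1,2-dioxane fused at C5–C6 to a γ-lactone; 5S,6R), via hydroxy acid 27 (not isolated)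
Conditions: HF·pyridine, pyridine, THF, 0 °C to rt; then EDCI·HCl, DMAP, CH2Cl2, rt
Reagents that add atoms: none
Why: Fluoride desilylation frees the C5 hydroxyl, and carbodiimide lactonisation onto the trans-disposed acetic acid arm closes the trans-fused γ-lactone that locks the dioxane chair.

Step 17
Reactants: 28 trans-fused peroxyacetal lactone; 13 potassium alkenyltrifluoroborate
Product: 29 6-O-TBS-8-O-TES-protected target (C3 of the dioxane R, alkenyl group axial)
Conditions: BF3·OEt2 (3 equiv), CH2Cl2–MeCN, −40 °C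
Reagents that add atoms: none
Why: Proposed new method: BF3 abstracts fluoride from 13 to give an alkenyldifluoroborane that binds the exocyclic methoxy group, ionises it to the cyclic peroxycarbenium ion and transfers the alkenyl group from the resulting borate to C3 along the axial trajectory of the lactone-locked half-chair, syn to the axial C5–H and anti to the axial C6 methyl, which sets C3 (R); the closest known reactions are the BF3-mediated coupling of potassium alkenyltrifluoroborates with O,O-acetals and the Lewis-acid substitution of 3-alkoxy-1,2-dioxanes by silyl nucleophiles.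

Step 18
Reactants: 29 bis-silyl ether
Product: 30 target CNP0162504.1
Conditions: HF·pyridine, pyridine, THF, 0 °C to rt
Reagents that add atoms: none
Why: Buffered fluoride desilylation removes both silyl ethers under conditions too mild for the peroxide, the lactone or acid cyclisation of the 8-hydroxyl onto the methylene group.

Compound list
1 | (+)-larixol, (13S)-labda-8(17),14-diene-6α,13-diol | C=C[C@@](C)(O)CC[C@@H]1[C@@]2(C)CCCC(C)(C)[C@@H]2[C@@H](O)CC1=C | starting material
2 | 6α-hydroxy-14,15-dinorlabd-8(17)-en-13-one | CC(=O)CC[C@@H]1[C@@]2(C)CCCC(C)(C)[C@@H]2[C@@H](O)CC1=C | intermediate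
3 | 6α,8α-dihydroxy-14,15-dinorlabdan-13-one | CC(=O)CC[C@@H]1[C@@]2(C)CCCC(C)(C)[C@@H]2[C@@H](O)C[C@@]1(C)O | intermediate
4 | 13-methoxy-8α,13-epoxy-14,15-dinorlabdan-6α-ol (C13 anomers) | COC1(C)CC[C@@H]2[C@@]3(C)CCCC(C)(C)[C@@H]3[C@@H](O)C[C@@]2(C)O1 | intermediate
5 | 6α,18-epoxy-13-methoxy-8α,13-epoxy-14,15-dinorlabdane | COC1(C)CC[C@@H]2[C@@]3(C)CCC[C@@](C)(CO4)[C@@H]3[C@@H]4C[C@@]2(C)O1 | intermediate
6 | 13-methoxy-8α,13-epoxy-14,15-dinorlabdan-18,6α-olide | COC1(C)CC[C@@H]2[C@@]3(C)CCC[C@@](C)(C(=O)O4)[C@@H]3[C@@H]4C[C@@]2(C)O1 | intermediate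
7 | methyl 6α-hydroxy-13-methoxy-8α,13-epoxy-14,15-dinorlabdan-18-oate | COC1(C)CC[C@@H]2[C@@]3(C)CCC[C@@](C)(C(=O)OC)[C@@H]3[C@@H](O)C[C@@]2(C)O1 | intermediate
8 | 6-O-TBS ether of 7 | COC1(C)CC[C@@H]2[C@@]3(C)CCC[C@@](C)(C(=O)OC)[C@@H]3[C@@H](O[Si](C)(C)C(C)(C)C)C[C@@]2(C)O1 | intermediate
9 | methyl 6α-(TBS-oxy)-8α-hydroxy-13-oxo-14,15-dinorlabdan-18-oate | CC(=O)CC[C@@H]1[C@@]2(C)CCC[C@@](C)(C(=O)OC)[C@@H]2[C@@H](O[Si](C)(C)C(C)(C)C)C[C@@]1(C)O | intermediate
10 | 13(16)-en-13-yl triflate with free 8α-hydroxyl | C=C(OS(=O)(=O)C(F)(F)F)CC[C@@H]1[C@@]2(C)CCC[C@@](C)(C(=O)OC)[C@@H]2[C@@H](O[Si](C)(C)C(C)(C)C)C[C@@]1(C)O | intermediate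
11 | 13(16)-en-13-yl triflate, 6-O-TBS, 8-O-TES | C=C(OS(=O)(=O)C(F)(F)F)CC[C@@H]1[C@@]2(C)CCC[C@@](C)(C(=O)OC)[C@@H]2[C@@H](O[Si](C)(C)C(C)(C)C)C[C@@]1(C)O[Si](CC)(CC)CC | intermediate
12 | C13 alkenyl pinacol boronate, 6-O-TBS, 8-O-TES | C=C(B1OC(C)(C)C(C)(C)O1)CC[C@@H]2[C@@]3(C)CCC[C@@](C)(C(=O)OC)[C@@H]3[C@@H](O[Si](C)(C)C(C)(C)C)C[C@@]2(C)O[Si](CC)(CC)CC | intermediate
13 | potassium C13 alkenyltrifluoroborate, 6-O-TBS, 8-O-TES | [K+].C=C([B-](F)(F)F)CC[C@@H]1[C@@]2(C)CCC[C@@](C)(C(=O)OC)[C@@H]2[C@@H](O[Si](C)(C)C(C)(C)C)C[C@@]1(C)O[Si](CC)(CC)CC | intermediate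
14 | 1,1,3,3-tetramethoxypropane | COC(OC)CC(OC)OC | starting material
15 | sodium (E)-3-oxoprop-1-en-1-olate | [Na+].[O-]/C=C/C=O | intermediate
16 | (E)-3-(tert-butyldimethylsilyloxy)acrolein | O=C/C=C/O[Si](C)(C)C(C)(C)C | intermediate
17 | lithium (E)-3-(TBS-oxy)-1-(tributylstannyl)prop-2-en-1-olate (racemic) | [Li+].[O-]C(/C=C/O[Si](C)(C)C(C)(C)C)[Sn](CCCC)(CCCC)CCCC | intermediate
18 | (E)-3-(TBS-oxy)acryloyl tributylstannane | CCCC[Sn](CCCC)(CCCC)C(=O)/C=C/O[Si](C)(C)C(C)(C)C | intermediate
19 | (S,E)-3-(TBS-oxy)-1-(tributylstannyl)prop-2-en-1-ol | CCCC[Sn](CCCC)(CCCC)[C@H](O)/C=C/O[Si](C)(C)C(C)(C)C | intermediate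
20 | (S,E)-[1,3-bis(TBS-oxy)allyl]tributylstannane | CCCC[Sn](CCCC)(CCCC)[C@H](O[Si](C)(C)C(C)(C)C)/C=C/O[Si](C)(C)C(C)(C)C | intermediate
21 | trimethyl(3-methylbut-3-en-1-yn-1-yl)silane | C=C(C)C#C[Si](C)(C)C | starting material
22 | 2-hydroperoxy-2-methoxy-4-(trimethylsilyl)but-3-yne (racemic) | COC(C)(OO)C#C[Si](C)(C)C | intermediate
23 | acyclic SE2′ adduct: trimethylsilyl peroxide at C6 (R), TBS ether at C5 (S), Z enol silane | C[Si](C)(C)OO[C@](C)(C#C[Si](C)(C)C)[C@@H](O[Si](C)(C)C(C)(C)C)/C=C\O[Si](C)(C)C(C)(C)C | intermediate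
24 | (5S,6R)-3,5-bis(TBS-oxy)-6-methyl-6-[(trimethylsilyl)ethynyl]-1,2-dioxane (C3 anomers) | CC(C)(C)[Si](C)(C)OC1C[C@H](O[Si](C)(C)C(C)(C)C)[C@@](C)(C#C[Si](C)(C)C)OO1 | intermediate
25 | (5S,6R)-3-methoxy-6-methyl-5-(TBS-oxy)-6-[(trimethylsilyl)ethynyl]-1,2-dioxane (C3 anomers) | COC1C[C@H](O[Si](C)(C)C(C)(C)C)[C@@](C)(C#C[Si](C)(C)C)OO1 | intermediate
26 | 2-[(5S,6R)-3-methoxy-6-methyl-5-(TBS-oxy)-1,2-dioxan-6-yl]acetic acid | COC1C[C@H](O[Si](C)(C)C(C)(C)C)[C@@](C)(CC(=O)O)OO1 | intermediate
27 | 2-[(5S,6R)-5-hydroxy-3-methoxy-6-methyl-1,2-dioxan-6-yl]acetic acid | COC1C[C@H](O)[C@@](C)(CC(=O)O)OO1 | intermediate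
28 | trans-fused peroxyacetal lactone (3-methoxy-1,2-dioxane fused at C5–C6 to a γ-lactone; 5S,6R) | COC1C[C@@H]2OC(=O)C[C@@]2(C)OO1 | intermediate
29 | 6-O-TBS-8-O-TES ether of the target | C=C(CC[C@@H]1[C@@]2(C)CCC[C@@](C)(C(=O)OC)[C@@H]2[C@@H](O[Si](C)(C)C(C)(C)C)C[C@@]1(C)O[Si](CC)(CC)CC)[C@H]1C[C@@H]2OC(=O)C[C@@]2(C)OO1 | intermediate
30 | CNP0162504.1 | C=C(CC[C@@H]1[C@@]2(C)CCC[C@@](C)(C(=O)OC)[C@@H]2[C@@H](O)C[C@@]1(C)O)[C@H]1C[C@@H]2OC(=O)C[C@@]2(C)OO1 | target

Total step count: 18. Longest linear sequence: 11 steps (steps 1–9, 17, 18).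

Steps most likely to fail

Step 17 (proposed new method). The methyl peroxyacetal may ionise at the ring O–C bond instead of losing methoxide, which opens the dioxane. The hindered 1,1-disubstituted alkenyl group may also transfer too slowly, so that protodeboronation or loss of the tertiary silyl ether takes over. Fallback, from 11 back to 29, with known reactions only: an asymmetric Nozaki–Hiyama–Kishi coupling of 11 (CrCl2, NiCl2 cat., chiral sulfonamide ligand) with methyl (E)-3-methyl-6-oxohex-3-enoate F1 (from acetal ester F9 of the next fallback by mild acid hydrolysis) gives the (14S)-allylic alcohol F2. Mesylation gives mesylate F3. Shi epoxidation of the trisubstituted alkene gives the (16S,17S)-epoxy mesylate F4. Perhydrolysis with ethereal H2O2 and catalytic H3PMo12O40 opens the epoxide at the tertiary carbon with inversion to give the β-hydroxy hydroperoxide F5. Cs2CO3 then closes the dioxane by SN2 displacement of the mesylate with inversion and lactonises, which gives 29.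

Step 14. A Lewis-acid-promoted 1,3-stannyl shift before C–C bond formation would erode the chirality transfer to C5. The facial pairing that sets C6 may be poor, and part of the stannane may react through its central carbon as a plain enol silane. Fallback, from 14 back to 28: controlled hydrolysis of 14 gives 3,3-dimethoxypropanal F6; isopropenylmagnesium bromide gives allylic alcohol F7; methyl chloroformate gives carbonate F8. Methoxycarbonylation (Pd(OAc)2, PPh3, CO, MeOH) then gives the (E)-β,γ-unsaturated ester F9, and Shi epoxidation gives epoxide F10. H2O2 with H3PMo12O40 opens it with inversion at the tertiary carbon to give hydroxy hydroperoxide F11, and camphorsulfonic acid closes the peroxyacetal and the lactone to 28.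

Step 15. The borane may reduce the peroxide bond, and the basic oxidation may fragment the peroxyacetal through its acetal C–H (Kornblum–DeLaMare-type cleavage). Fallback, from 25 back to 28: buffered Bu4NF/AcOH removes both silyl groups to give alkynol F12. Anti-Markovnikov hydration with CpRu(MeCN)3PF6 and a bipyridyl ligand gives the aldehyde, which closes to lactol F13. TEMPO with PhI(OAc)2 oxidises the lactol to 28.

Further compounds
F1 | step 17 | methyl (E)-3-methyl-6-oxohex-3-enoate | COC(=O)C/C(C)=C/CC=O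
F2 | step 17 | (14S)-allylic alcohol from 11 and F1 (6-O-TBS, 8-O-TES) | C=C(CC[C@@H]1[C@@]2(C)CCC[C@@](C)(C(=O)OC)[C@@H]2[C@@H](O[Si](C)(C)C(C)(C)C)C[C@@]1(C)O[Si](CC)(CC)CC)[C@@H](O)C/C=C(\C)CC(=O)OC
F3 | step 17 | (14S)-mesylate of F2 | C=C(CC[C@@H]1[C@@]2(C)CCC[C@@](C)(C(=O)OC)[C@@H]2[C@@H](O[Si](C)(C)C(C)(C)C)C[C@@]1(C)O[Si](CC)(CC)CC)[C@@H](OS(C)(=O)=O)C/C=C(\C)CC(=O)OC
F4 | step 17 | (16S,17S)-epoxy mesylate | C=C(CC[C@@H]1[C@@]2(C)CCC[C@@](C)(C(=O)OC)[C@@H]2[C@@H](O[Si](C)(C)C(C)(C)C)C[C@@]1(C)O[Si](CC)(CC)CC)[C@@H](OS(C)(=O)=O)C[C@@H]1O[C@@]1(C)CC(=O)OC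
F5 | step 17 | β-hydroxy hydroperoxide mesylate | C=C(CC[C@@H]1[C@@]2(C)CCC[C@@](C)(C(=O)OC)[C@@H]2[C@@H](O[Si](C)(C)C(C)(C)C)C[C@@]1(C)O[Si](CC)(CC)CC)[C@@H](OS(C)(=O)=O)C[C@H](O)[C@@](C)(CC(=O)OC)OO
F6 | step 14 | 3,3-dimethoxypropanal | COC(OC)CC=O
F7 | step 14 | 5,5-dimethoxy-2-methylpent-1-en-3-ol (racemic) | COC(OC)CC(O)C(C)=C
F8 | step 14 | methyl carbonate of F7 | COC(=O)OC(CC(OC)OC)C(C)=C
F9 | step 14 | methyl (E)-6,6-dimethoxy-3-methylhex-3-enoate | COC(OC)C/C=C(\C)CC(=O)OC
F10 | step 14 | methyl 2-[(2S,3S)-3-(2,2-dimethoxyethyl)-2-methyloxiran-2-yl]acetate | COC(OC)C[C@@H]1O[C@@]1(C)CC(=O)OC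
F11 | step 14 | methyl (3R,4S)-3-hydroperoxy-4-hydroxy-6,6-dimethoxy-3-methylhexanoate | COC(OC)C[C@H](O)[C@@](C)(CC(=O)OC)OO
F12 | step 15 | (5S,6R)-6-ethynyl-3-methoxy-6-methyl-1,2-dioxan-5-ol | COC1C[C@H](O)[C@@](C)(C#C)OO1
F13 | step 15 | trans-fused peroxyacetal lactol | COC1C[C@@H]2OC(O)C[C@@]2(C)OO1
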